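**Strategy.** Ring A carries both bromines meta to its methoxy group, so it is assembled with them in place and is not brominated. Its C6(Br)–C5H–C4(Br)–C3H segment corresponds to the C3–C6 diene of 3,5-dibromo-2-pyrone. The adjacent oxygenated carbons C1 and C2 are the two carbons of an alkyne. One thermal cycloaddition with CO2 extrusion forms C1–C6 and C2–C3. It delivers the aromatic ring with the diaryl ether in place and a boronate marking C2. The precursor is a 2-(methoxymethoxy)phenyl ynol ether capped with a pinacolboryl group. Oxidation, O-methylation, acetal cleavage and phenol-directed dibromination of ring B finish the synthesis.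

Key step: step 5

**Remarks on the chemistry**
- Numbering, ring A: C1 (O-aryl), C2 (OMe), C3–H, C4–Br, C5–H, C6–Br.
- Numbering, ring B: C1' (ether O), C2' (OH), C3'–Br, C4'–H, C5'–Br, C6'–H.
- The target has no stereocentre. The only geometric element on the route, the E-alkene of 7, is consumed in step 4.
- Ring B stays free of bromine until the last step because step 4 uses n-BuLi.
- The MOM acetal is kept because it tolerates carbonate, organolithium, neutral heating and peroxide. It leaves under conditions that spare the aryl methyl ether.

**Step 1**
Reactants: 1 coumalic acid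
Product: 3 3,5-dibromo-2H-pyran-2-one, via 5-bromo-2-pyrone 2 (not isolated)
Conditions: NBS (2.5 equiv), n-Bu4NBr (0.2 equiv), CHCl3, 50 °C
Reagents that add atoms: N-bromosuccinimide, O=C1CCC(=O)N1Br
Why: Hunsdiecker-type bromodecarboxylation replaces the C5 carboxyl group by bromine, and the resulting bromopyrone is then brominated by addition–elimination at C3, a sequence established for coumalic acid itself.

**Step 2**
Reactants: 4 catechol
Product: 5 2-(methoxymethoxy)phenol
Conditions: 4 (1.5 equiv), NaH (1.0 equiv), MOMCl (1.0 equiv), THF–DMF, 0 °C → rt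
Reagents that add atoms: chloromethyl methyl ether, COCCl
Why: Williamson-type O-alkylation of monosodium catecholate, in which surplus catechol holds back the bis-acetal; catechol leaves in the water wash and any bis-acetal stays neutral when 5 is extracted into base.

**Step 3**
Reactants: 5 2-(methoxymethoxy)phenol; 6 trichloroethylene
Product: 7 1-{[(E)-1,2-dichloroethenyl]oxy}-2-(methoxymethoxy)benzene
Conditions: 6 (2 equiv), K2CO3, DMF, 70 °C
Reagents that add atoms: none
Why: Carbonate dehydrochlorinates 6 and the phenoxide adds anti to the resulting chloroalkyne (the known vinylation of phenols with trichloroethylene), which should give the E-dichlorovinyl ether while the MOM acetal is inert to base.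

**Step 4**
Reactants: 7 1-{[(E)-1,2-dichloroethenyl]oxy}-2-(methoxymethoxy)benzene; 8 2-isopropoxy-4,4,5,5-tetramethyl-1,3,2-dioxaborolane
Product: 12 2-{[2-(methoxymethoxy)phenoxy]ethynyl}-4,4,5,5-tetramethyl-1,3,2-dioxaborolane, via chloroalkyne 9 (not isolated), via lithium acetylide 10 (not isolated), via lithium borate 11 (not isolated)
Conditions: n-BuLi (2.05 equiv), THF, −78 → −40 °C; 8, −78 °C; HCl·Et2O (1.0 equiv), −78 °C → rt; filtration under Ar, no chromatography
Reagents that add atoms: none
Why: β-Elimination of HCl followed by chlorine–lithium exchange is the standard way from 1,2-dichlorovinyl ethers to lithiated ynol ethers, and capture of a lithium acetylide by an isopropoxyboronate with release of the neutral ester by one equivalent of anhydrous acid is the standard alkynylboronate synthesis; at −78 °C both should outrun MOM-directed ring lithiation.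

**Step 5**
Reactants: 3 3,5-dibromo-2H-pyran-2-one; 12 2-{[2-(methoxymethoxy)phenoxy]ethynyl}-4,4,5,5-tetramethyl-1,3,2-dioxaborolane
Product: 14 2-{3,5-dibromo-2-[2-(methoxymethoxy)phenoxy]phenyl}-4,4,5,5-tetramethyl-1,3,2-dioxaborolane, via bridged lactone 13 (not isolated)
Conditions: 3 (1.3 equiv), dry o-xylene, 130 °C, Ar
Reagents that add atoms: none
Why: Proposed new method: a Diels–Alder addition of inverse electron demand joins the diene termini C3 and C6 of pyrone 3 to the two alkyne carbons of 12, and the strained dienyl lactone 13 then expels CO2 in a retro-(4+2) step, so the benzene ring appears at the correct oxidation level without an oxidant. The closest known reaction types are the thermal cycloaddition–decarboxylation of 2-pyrones with carbon- or silicon-substituted alkynyl pinacolboronates to arylboronates and the cycloadditions of 3 with enol ethers, whereas an oxygen-substituted alkynylboronate has not served as the two-carbon partner. Ring A is closed intermolecularly in (4+2) mode, C1–C6 and C2–C3 being made in the same event from four carbons of 3 and two of 12. Only regiochemistry needs control: lone-pair donation from oxygen, reinforced by the vacant p orbital on boron, places the largest HOMO coefficient on the boron-bearing carbon, which pairs with C6 of 3, the vinylogous acceptor terminus, and this leaves the aryloxy carbon to bond to C3–Br; sterics agree, since the bulky Bpin group ends up beside C–H and not beside C–Br. The two bridgehead stereocentres of 13 are transient and vanish on aromatisation, so no stereocentre has to be set. The O-aryl group offers no sp3 C–H for retro-ene fragmentation to a ketene, and the C–Br bonds, the MOM acetal and the boronate should be inert to neutral heating.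

**Step 6**
Reactants: 14 2-{3,5-dibromo-2-[2-(methoxymethoxy)phenoxy]phenyl}-4,4,5,5-tetramethyl-1,3,2-dioxaborolane
Product: 16 3,5-dibromo-2-[2-(methoxymethoxy)phenoxy]phenol, via aryl borate ester 15 (not isolated)
Conditions: 30% aq H2O2, NaOH, THF–H2O, 0 °C → rt
Reagents that add atoms: hydrogen peroxide, OO
Why: Boronate oxidation, in which hydroperoxide adds to boron, the aryl group migrates from boron to oxygen at the same ring carbon and 15 is hydrolysed; the process is indifferent to ortho crowding and harmless to aryl bromide and MOM groups.

**Step 7**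
Reactants: 16 3,5-dibromo-2-[2-(methoxymethoxy)phenoxy]phenol
Product: 17 1,5-dibromo-3-methoxy-2-[2-(methoxymethoxy)phenoxy]benzene
Conditions: MeI, K2CO3, acetone, 40 °C
Reagents that add atoms: iodomethane, CI
Why: Williamson O-methylation of the only free and rather acidic phenol.

**Step 8**
Reactants: 17 1,5-dibromo-3-methoxy-2-[2-(methoxymethoxy)phenoxy]benzene
Product: 18 2-(2,4-dibromo-6-methoxyphenoxy)phenol
Conditions: conc. HCl (cat.), MeOH, 50 °C
Reagents that add atoms: none
Why: Acid-catalysed acetal exchange with methanol removes the MOM group under conditions that leave the aryl methyl ether, the diaryl ether and the C–Br bonds untouched.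

**Step 9**
Reactants: 18 2-(2,4-dibromo-6-methoxyphenoxy)phenol
Product: 20 2,4-dibromo-6-(2,4-dibromo-6-methoxyphenoxy)phenol, via para-monobromide 19 (not isolated)
Conditions: Br2 (2.05 equiv), AcOH–CH2Cl2, 0 °C → rt
Reagents that add atoms: bromine, BrBr
Why: Electrophilic aromatic bromination, in which the free OH of ring B is by far the strongest activator and its only open para and ortho positions are C5' and C3', while ring A is deactivated by two bromines.

**Compound list**
1 | coumalic acid (2-oxo-2H-pyran-5-carboxylic acid) | OC(=O)C1=COC(=O)C=C1 | starting material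
2 | 5-bromo-2H-pyran-2-one | O=C1OC=C(Br)C=C1 | intermediate
3 | 3,5-dibromo-2H-pyran-2-one | O=C1OC=C(Br)C=C1Br | intermediate
4 | catechol | Oc1ccccc1O | starting material
5 | 2-(methoxymethoxy)phenol | COCOc1ccccc1O | intermediate
6 | trichloroethylene | ClC=C(Cl)Cl | starting material
7 | 1-{[(E)-1,2-dichloroethenyl]oxy}-2-(methoxymethoxy)benzene | COCOc1ccccc1O/C(Cl)=C\Cl | intermediate
8 | 2-isopropoxy-4,4,5,5-tetramethyl-1,3,2-dioxaborolane | CC(C)OB1OC(C)(C)C(C)(C)O1 | starting material
9 | 1-[(chloroethynyl)oxy]-2-(methoxymethoxy)benzene | COCOc1ccccc1OC#CCl | intermediate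
10 | lithium [2-(methoxymethoxy)phenoxy]acetylide | COCOc1ccccc1OC#C[Li] | intermediate
11 | lithium isopropoxy{[2-(methoxymethoxy)phenoxy]ethynyl}(pinacolato)borate | [Li+].COCOc1ccccc1OC#C[B-]1(OC(C)C)OC(C)(C)C(C)(C)O1 | intermediate
12 | 2-{[2-(methoxymethoxy)phenoxy]ethynyl}-4,4,5,5-tetramethyl-1,3,2-dioxaborolane | COCOc1ccccc1OC#CB1OC(C)(C)C(C)(C)O1 | intermediate
13 | 4,6-dibromo-8-[2-(methoxymethoxy)phenoxy]-7-(4,4,5,5-tetramethyl-1,3,2-dioxaborolan-2-yl)-2-oxabicyclo[2.2.2]octa-5,7-dien-3-one (racemic; the two bridgeheads are fixed relative to each other by the bicycle) | COCOc1ccccc1OC1=C(B2OC(C)(C)C(C)(C)O2)C2OC(=O)C1(Br)C=C2Br | intermediate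
14 | 2-{3,5-dibromo-2-[2-(methoxymethoxy)phenoxy]phenyl}-4,4,5,5-tetramethyl-1,3,2-dioxaborolane | COCOc1ccccc1Oc1c(Br)cc(Br)cc1B1OC(C)(C)C(C)(C)O1 | intermediate
15 | 2-{3,5-dibromo-2-[2-(methoxymethoxy)phenoxy]phenoxy}-4,4,5,5-tetramethyl-1,3,2-dioxaborolane | COCOc1ccccc1Oc1c(Br)cc(Br)cc1OB1OC(C)(C)C(C)(C)O1 | intermediate
16 | 3,5-dibromo-2-[2-(methoxymethoxy)phenoxy]phenol | COCOc1ccccc1Oc1c(Br)cc(Br)cc1O | intermediate
17 | 1,5-dibromo-3-methoxy-2-[2-(methoxymethoxy)phenoxy]benzene | COCOc1ccccc1Oc1c(Br)cc(Br)cc1OC | intermediate
18 | 2-(2,4-dibromo-6-methoxyphenoxy)phenol | COc1cc(Br)cc(Br)c1Oc1ccccc1O | intermediate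
19 | 4-bromo-2-(2,4-dibromo-6-methoxyphenoxy)phenol | COc1cc(Br)cc(Br)c1Oc1cc(Br)ccc1O | intermediate
20 | 2,4-dibromo-6-(2,4-dibromo-6-methoxyphenoxy)phenol (CNP0236935.0) | COc1cc(Br)cc(Br)c1Oc1cc(Br)cc(Br)c1O | target

**Total step count:** 9.
**Longest linear sequence:** 8 steps (4 → 5 → 7 → 12 → 14 → 16 → 17 → 18 → 20). Step 1 is a one-step side branch.

**Steps most likely to fail**

**1. Step 5.** The cycloaddition may be slower than thermal oligomerisation or adventitious protodeboronation of the ynol ether. Regiocontrol may also erode if the boron acceptor offsets the oxygen donor. The fallback uses known chemistry, sets out from 5 and comes back at 16; ring A is then bought and not built. Phenol 5 displaces fluoride from commercial 3,5-dibromo-2-fluorobenzaldehyde (O=Cc1cc(Br)cc(Br)c1F) in a nucleophilic aromatic substitution activated by the ortho formyl group (K2CO3, DMF, 80 °C). This should give 3,5-dibromo-2-[2-(methoxymethoxy)phenoxy]benzaldehyde F1. Baeyer–Villiger oxidation (mCPBA, NaHCO3, CH2Cl2), with the ortho aryloxy group assisting aryl migration, should give 3,5-dibromo-2-[2-(methoxymethoxy)phenoxy]phenyl formate F2. Methanolysis (K2CO3, MeOH) then releases 16.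

**2. Step 4.** The C(sp)–B bond may be lost, or HCl or water may add across the electron-rich triple bond, while the borate is neutralised and the product is handled. The fallback sets out from 7 and comes back at 16, with silicon replacing boron as the placeholder for the C2 oxygen.
- Acetylide 10 is generated as before through 9 and trapped with ClSiMe2H. No acid quench is needed, and the product {[2-(methoxymethoxy)phenoxy]ethynyl}dimethylsilane F3 should tolerate aqueous work-up and silica gel.
- Heating F3 with 3 in o-xylene should pass through 4,6-dibromo-7-(dimethylsilyl)-8-[2-(methoxymethoxy)phenoxy]-2-oxabicyclo[2.2.2]octa-5,7-dien-3-one F4. Loss of CO2 should then give {3,5-dibromo-2-[2-(methoxymethoxy)phenoxy]phenyl}dimethylsilane F5.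
- The regiochemical bias should be at least as strong as with boron, because positive charge building on the oxygen-bearing carbon is β to silicon.
- Tamao oxidation (30% H2O2, KF, KHCO3, THF–MeOH) converts F5 into 16.

**3. Step 9.** Site control may be incomplete when both bromines arrive in one undirected operation. Possible outcomes are over-bromination of ring B para to the ether oxygen, attack on ring A next to the methoxy group, or a stalled second substitution. The fallback sets out from 18 and comes back at 20. It replaces the double substitution by two separately directed halogenations with purification between them. n-Bu4NBr3 (1.0 equiv, CH2Cl2–MeOH, rt) is a mild para-selective brominating agent for phenols and should stop at 19, which is isolated. NBS with catalytic i-Pr2NH in CH2Cl2 then delivers bromine from an N-bromoamine hydrogen-bonded to the phenolic OH, so it goes to the single free ortho position C3' and gives 20.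

**Further compounds**
F1 | step 5 | 3,5-dibromo-2-[2-(methoxymethoxy)phenoxy]benzaldehyde | COCOc1ccccc1Oc1c(Br)cc(Br)cc1C=O
F2 | step 5 | 3,5-dibromo-2-[2-(methoxymethoxy)phenoxy]phenyl formate | COCOc1ccccc1Oc1c(Br)cc(Br)cc1OC=O
F3 | step 4 | {[2-(methoxymethoxy)phenoxy]ethynyl}dimethylsilane | COCOc1ccccc1OC#C[SiH](C)C
F4 | step 4 | 4,6-dibromo-7-(dimethylsilyl)-8-[2-(methoxymethoxy)phenoxy]-2-oxabicyclo[2.2.2]octa-5,7-dien-3-one (racemic) | COCOc1ccccc1OC1=C([SiH](C)C)C2OC(=O)C1(Br)C=C2Br
F5 | step 4 | {3,5-dibromo-2-[2-(methoxymethoxy)phenoxy]phenyl}dimethylsilane | COCOc1ccccc1Oc1c(Br)cc(Br)cc1[SiH](C)C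
F0 | step 9 | none | none
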